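The strategy disconnects ring C at two neighbouring carbons: its C1–O bond to ring B and its C2–OH. These, together with the C3 methoxy, form a 1,2,3-trioxygenated edge that maps onto a 3-methoxybenzyne whose strained C1≡C2 bond accepts an oxygen nucleophile at C1 and an electrophile at C2. The key step does both at once: the phenoxide of the ring A–ring B diaryl ether attacks C1 and iodine, a stand-in for the hydroxyl, lands on C2. The precursors are that dimer phenol, built by a CuI-catalysed etherification, and a 5-allyl-3-methoxy-2-silylaryl triflate obtained by C–H borylation and allylation of a commercial aryne precursor.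

Key step: step 7

Assumption: 3-methoxy-2-(trimethylsilyl)phenyl trifluoromethanesulfonate (6), the usual precursor of 3-methoxybenzyne, is taken as a purchasable compound. Ring C is numbered C1 (ether carbon), C2 (hydroxyl carbon), C3 (methoxy carbon), C5 (allyl carbon).

Design remarks:
- The allyl group of the aryne precursor is attached after the C–Si and C–OTf bonds already exist, so no directed lithiation has to be run on an allylarene with acidic benzylic/allylic hydrogens.
- The dimer phenol is made by established copper chemistry, so that only step 7 is without precedent.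
- The phenoxide is preformed with KH, so that no hydrogencarbonate or other proton donor accompanies the aryl anion in the key step.

Step 1
Reactants: 1 eugenol (4-allyl-2-methoxyphenol)
Product: 2 4-allyl-2-bromo-6-methoxyphenol
Conditions: NBS (1.0 equiv), iPr2NH (cat.), CH2Cl2, 0 °C, dark
Reagents that add atoms: N-bromosuccinimide, O=C1CCC(=O)N1Br
Why: Amine-catalysed electrophilic aromatic bromination of a phenol; the hydroxyl directs bromine to its only free ortho position (para is blocked by the allyl group), and at 0 °C in the dark the phenol ring should react far faster than the terminal alkene or the benzylic CH2.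

Step 2
Reactants: 2 4-allyl-2-bromo-6-methoxyphenol
Product: 3 5-allyl-1-bromo-3-methoxy-2-(methoxymethoxy)benzene
Conditions: MOMCl, iPr2NEt, CH2Cl2, 0 °C → rt
Reagents that add atoms: chloromethyl methyl ether, COCCl
Why: O-alkylation of the phenol (methoxymethyl protection) masks the acidic hydroxyl so that the bromide can act as the electrophile in the following etherification, and the small reagent should reach the flanked oxygen without difficulty.

Step 3
Reactants: 3 5-allyl-1-bromo-3-methoxy-2-(methoxymethoxy)benzene; 1 eugenol
Product: 4 5-allyl-1-(4-allyl-2-methoxyphenoxy)-3-methoxy-2-(methoxymethoxy)benzene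
Conditions: CuI (10 mol%), N,N-dimethylglycine·HCl (30 mol%), Cs2CO3, 1,4-dioxane, 90 °C
Reagents that add atoms: none
Why: Ullmann-type diaryl ether synthesis with an amino acid ligand, a reaction type established for allyl-bearing phenols and electron-rich aryl bromides; the carbonate base at 90 °C is too weak to move the allyl double bonds into conjugation.

Step 4
Reactants: 4 5-allyl-1-(4-allyl-2-methoxyphenoxy)-3-methoxy-2-(methoxymethoxy)benzene
Product: 5 4-allyl-2-(4-allyl-2-methoxyphenoxy)-6-methoxyphenol (dimer phenol)
Conditions: conc. HCl (cat.), MeOH, 45 °C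
Reagents that add atoms: none
Why: Acid-catalysed transacetalisation removes the methoxymethyl group as dimethoxymethane, while aryl methyl ethers, the diaryl ether and the terminal alkenes are inert to dilute methanolic acid.

Step 5
Reactants: 6 3-methoxy-2-(trimethylsilyl)phenyl trifluoromethanesulfonate
Product: 7 3-methoxy-5-(4,4,5,5-tetramethyl-1,3,2-dioxaborolan-2-yl)-2-(trimethylsilyl)phenyl trifluoromethanesulfonate
Conditions: B2pin2 (1.0 equiv), [Ir(OMe)(cod)]2 (1.5 mol%), 4,4'-di-tert-butyl-2,2'-bipyridine (3 mol%), MTBE, 60 °C
Reagents that add atoms: bis(pinacolato)diboron, CC1(C)OB(OC1(C)C)B1OC(C)(C)C(C)(C)O1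
Why: Sterically governed C–H borylation with [Ir(OMe)(cod)]2 and a bipyridine ligand; C5 is the only ring C–H without an ortho substituent, and the neutral, fluoride-free conditions are known to leave the silyl and triflate groups of such aryne precursors intact.

Step 6
Reactants: 7 3-methoxy-5-(4,4,5,5-tetramethyl-1,3,2-dioxaborolan-2-yl)-2-(trimethylsilyl)phenyl trifluoromethanesulfonate; 8 allyl bromide
Product: 9 5-allyl-3-methoxy-2-(trimethylsilyl)phenyl trifluoromethanesulfonate
Conditions: Pd(PPh3)4 (5 mol%), K2CO3, THF–H2O, 60 °C
Reagents that add atoms: none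
Why: Suzuki–Miyaura allyl–aryl coupling; zerovalent palladium inserts into allyl bromide far faster than into the aryl triflate shielded by the ortho silyl group, the aryl group is transferred from boron under mild carbonate activation, and the absence of fluoride keeps the silyl triflate pair dormant.

Step 7
Reactants: 5 4-allyl-2-(4-allyl-2-methoxyphenoxy)-6-methoxyphenol; 9 5-allyl-3-methoxy-2-(trimethylsilyl)phenyl trifluoromethanesulfonate
Product: 13 5-allyl-1-(4-allyl-2-methoxyphenoxy)-2-(5-allyl-2-iodo-3-methoxyphenoxy)-3-methoxybenzene, via potassium phenoxide 10 (not isolated), via 5-allyl-3-methoxybenzyne 11 (not isolated), via C2 arylpotassium 12 (not isolated)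
Conditions: KH, THF, 0 °C; then 9 (1.3 equiv, slow addition), n-C4F9I (3 equiv), KF, 18-crown-6, THF, 20 °C, dark, argon
Reagents that add atoms: nonafluoro-1-iodobutane, FC(F)(F)C(F)(F)C(F)(F)C(F)(F)I
Why: Proposed new method: fluoride attacks silicon of 9 and triflate departs, giving aryne 11, whose triple bond is distorted by the inductively withdrawing C3 methoxy so that C1 is the more electrophilic terminus; phenoxide 10 adds there and the C2 anion 12, stabilised by the adjacent methoxy, takes iodine from C4F9I by halogen-bond (ate-type) transfer, the perfluorobutyl anion collapsing to octafluorobutene and fluoride, which sustains aryne release. The closest known reaction types are the fluoride-triggered O-arylation of phenols with silylaryl triflates and the heteroatom–iodine 1,2-difunctionalisation of arynes that uses perfluoroalkyl iodides as iodine donors. No ring is closed and no stereocentre is created. The step needs regioselectivity (oxygen on C1, iodine on C2), which the C3 methoxy secures, and it needs iodination to outrun protonation, which the proton-free medium (phenoxide preformed with KH, THF, no acetonitrile or hydrogencarbonate) and the excess of iodide secure. Aryne capture is expected to tolerate the two ortho substituents of the phenoxide, and at 20 °C in the dark neither allyl-to-propenyl migration nor radical addition of the iodide to the allyl groups should compete.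

Step 8
Reactants: 13 5-allyl-1-(4-allyl-2-methoxyphenoxy)-2-(5-allyl-2-iodo-3-methoxyphenoxy)-3-methoxybenzene
Product: 16 4-allyl-2-[4-allyl-2-(4-allyl-2-methoxyphenoxy)-6-methoxyphenoxy]-6-methoxyphenol (target), via arylmagnesium chloride 14 (not isolated), via dimethyl arylboronate 15 (not isolated)
Conditions: iPrMgCl·LiCl, THF, −20 → 0 °C; B(OMe)3, −20 °C → rt; 30% H2O2, aq. NaOH, 0 °C
Reagents that add atoms: hydrogen peroxide, OO
Why: Iodine–magnesium exchange (Knochel type) is favoured at an aryl iodide flanked by two coordinating ether oxygens and spares ethers and unactivated alkenes; the Grignard reagent is borylated and the boronate oxidised with 1,2-aryl shift from boron to oxygen, conditions to which isolated terminal alkenes are inert.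

Compound list
1 | eugenol (4-allyl-2-methoxyphenol) | C=CCc1ccc(O)c(OC)c1 | starting material
2 | 4-allyl-2-bromo-6-methoxyphenol | C=CCc1cc(Br)c(O)c(OC)c1 | intermediate
3 | 5-allyl-1-bromo-3-methoxy-2-(methoxymethoxy)benzene | C=CCc1cc(Br)c(OCOC)c(OC)c1 | intermediate
4 | 5-allyl-1-(4-allyl-2-methoxyphenoxy)-3-methoxy-2-(methoxymethoxy)benzene | C=CCc1ccc(Oc2cc(CC=C)cc(OC)c2OCOC)c(OC)c1 | intermediate
5 | 4-allyl-2-(4-allyl-2-methoxyphenoxy)-6-methoxyphenol (dimer phenol) | C=CCc1ccc(Oc2cc(CC=C)cc(OC)c2O)c(OC)c1 | intermediate
6 | 3-methoxy-2-(trimethylsilyl)phenyl trifluoromethanesulfonate | COc1cccc(OS(=O)(=O)C(F)(F)F)c1[Si](C)(C)C | starting material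
7 | 3-methoxy-5-(4,4,5,5-tetramethyl-1,3,2-dioxaborolan-2-yl)-2-(trimethylsilyl)phenyl trifluoromethanesulfonate | COc1cc(B2OC(C)(C)C(C)(C)O2)cc(OS(=O)(=O)C(F)(F)F)c1[Si](C)(C)C | intermediate
8 | allyl bromide (3-bromoprop-1-ene) | C=CCBr | starting material
9 | 5-allyl-3-methoxy-2-(trimethylsilyl)phenyl trifluoromethanesulfonate | C=CCc1cc(OC)c([Si](C)(C)C)c(OS(=O)(=O)C(F)(F)F)c1 | intermediate
10 | potassium 4-allyl-2-(4-allyl-2-methoxyphenoxy)-6-methoxyphenoxide | C=CCc1ccc(Oc2cc(CC=C)cc(OC)c2[O-])c(OC)c1.[K+] | intermediate (not isolated)
11 | 5-allyl-3-methoxybenzyne | C=CCC1=CC#CC(OC)=C1 | intermediate (not isolated)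
12 | C2 arylpotassium adduct of 10 and 11 (anion on ring C between the new ether oxygen and the methoxy) | C=CCc1ccc(Oc2cc(CC=C)cc(OC)c2Oc2cc(CC=C)cc(OC)[c-]2)c(OC)c1.[K+] | intermediate (not isolated)
13 | 5-allyl-1-(4-allyl-2-methoxyphenoxy)-2-(5-allyl-2-iodo-3-methoxyphenoxy)-3-methoxybenzene | C=CCc1ccc(Oc2cc(CC=C)cc(OC)c2Oc2cc(CC=C)cc(OC)c2I)c(OC)c1 | intermediate
14 | arylmagnesium chloride from 13 (MgCl in place of iodine) | C=CCc1ccc(Oc2cc(CC=C)cc(OC)c2Oc2cc(CC=C)cc(OC)c2[Mg]Cl)c(OC)c1 | intermediate (not isolated)
15 | dimethyl arylboronate from 14 (B(OMe)2 in place of MgCl) | C=CCc1ccc(Oc2cc(CC=C)cc(OC)c2Oc2cc(CC=C)cc(OC)c2B(OC)OC)c(OC)c1 | intermediate (not isolated)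
16 | 4-allyl-2-[4-allyl-2-(4-allyl-2-methoxyphenoxy)-6-methoxyphenoxy]-6-methoxyphenol | C=CCc1ccc(Oc2cc(CC=C)cc(OC)c2Oc2cc(CC=C)cc(OC)c2O)c(OC)c1 | target

Total step count: 8
Longest linear sequence: 6 steps (steps 1, 2, 3, 4, 7, 8 from eugenol)

Steps most likely to fail

1. Step 7 (proposed new method). Three processes may intervene. The C2 aryl anion may be protonated by adventitious proton donors or by the benzylic/allylic C–H bonds before iodine transfer, leaving hydrogen where iodine should sit. Perfluorobutyl radicals may add across the allyl groups if electron transfer from the phenoxide occurs. The phenoxide may be consumed by the fluoroalkene by-product. The fallback uses known chemistry and sets out from dimer phenol 5 together with bromide 3. An Ullmann-type etherification under conditions developed for hindered phenols (CuI, picolinic acid, K3PO4, DMSO, 90 °C) should give 5-allyl-1-(4-allyl-2-methoxyphenoxy)-2-[5-allyl-3-methoxy-2-(methoxymethoxy)phenoxy]-3-methoxybenzene F1. Its methoxymethyl group is then removed with catalytic HCl in MeOH at 45 °C, and the route is rejoined at target 16; iodide 13 is bypassed.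

2. Step 6. Zerovalent palladium may insert into the aryl triflate, the aqueous base may erode the silyl triflate pair, or a palladium hydride may shift the new allyl double bond into conjugation. The fallback reverses the polarity of the coupling and sets out from boronate 7. Bromodeboronation with CuBr2 in MeOH–H2O at 80 °C should give 5-bromo-3-methoxy-2-(trimethylsilyl)phenyl trifluoromethanesulfonate F2. A base-free and fluoride-free Stille coupling with allyltributylstannane (Pd(PPh3)4, toluene, 100 °C), selective for the unhindered C–Br bond over the shielded C–OTf bond, then returns to aryne precursor 9.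

3. Step 3. Oxidative addition at the electron-rich, ortho-substituted bromide may be sluggish, so that hydrodebromination or slow isomerisation of the allyl groups at 90 °C erodes the coupling. The fallback changes the bond-forming mode from aryl halide substitution to oxidative coupling and sets out from bromide 3. Bromine–lithium exchange (n-BuLi, THF, −78 °C, faster than allylic deprotonation at this temperature), quench with B(OiPr)3 and work-up with aqueous NH4Cl should give [5-allyl-3-methoxy-2-(methoxymethoxy)phenyl]boronic acid F3. A Chan–Lam–Evans coupling with eugenol 1 (Cu(OAc)2, pyridine, 4 Å molecular sieves, CH2Cl2, air, rt) then returns to protected dimer 4.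

Further compounds
F1 | step 7 | 5-allyl-1-(4-allyl-2-methoxyphenoxy)-2-[5-allyl-3-methoxy-2-(methoxymethoxy)phenoxy]-3-methoxybenzene | C=CCc1ccc(Oc2cc(CC=C)cc(OC)c2Oc2cc(CC=C)cc(OC)c2OCOC)c(OC)c1
F2 | step 6 | 5-bromo-3-methoxy-2-(trimethylsilyl)phenyl trifluoromethanesulfonate | COc1cc(Br)cc(OS(=O)(=O)C(F)(F)F)c1[Si](C)(C)C
F3 | step 3 | [5-allyl-3-methoxy-2-(methoxymethoxy)phenyl]boronic acid | C=CCc1cc(B(O)O)c(OCOC)c(OC)c1
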